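## Analysis of the target

Atoms are numbered as in a germacrane: ring carbons C1–C10, C14 the CH2OH carbon on C10, C15 the carbonyl on C4, and C11 (with carbonyl C12 and methylene C13) on C7.

The target 26 is a ten-membered carbocycle that carries two five-membered lactones. One is a butenolide (C15 carbonyl on C4, lactone oxygen on C6, C4=C5 shared with the large ring). The other is an α-methylene-γ-butyrolactone (C11=C13, C12 carbonyl, lactone oxygen on C8) fused at C7–C8. Because C15 and C6 are cis in the five-membered ring, C3 and C6 are trans across C4=C5, so the large ring holds a trans double bond (the CIP label is Z only because C15 outranks C3). There are five stereocentres: C3 (S, isobutyrate), C6 (R), C7 (S), C8 (R) and C10 (R, CH2OH). C6–C7–C8 form a contiguous triad with a trans-fused lactone, whereas C10 is one methylene away from C8 and C3 two methylenes away from C10, so C3 and C10 need their own reagent control. The sensitive groups are the exocyclic methylene lactone (a Michael acceptor), the C6–H γ-proton of the butenolide (more acidic than the C11 protons of a saturated lactone; its removal would epimerise C6 and could expel the C3 acyloxy group), the allylic C3 ester and the primary alcohol. The difficulty is to close a medium ring with a trans alkene between two lactones while setting C6 and C7, and then to introduce the methylene without base. The strategy rests on one feature: C6 is the γ-carbon of the C4 butenolide and C7 the β-carbon of the C12 lactone. The ring bond C6–C7 therefore joins the nucleophilic terminus of a 2-silyloxyfuran to the electrophilic β-position of a furan-2(5H)-one, and the two lactone rings can exist before the large ring, linked only by C9–C10–C1–C2–C3.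

## Retrosynthetic reasoning

**26 to 25 (O14–Si).** The primary hydroxyl is kept silylated to the end, because a free alcohol would interfere with the silyl triflate, the Lewis acid and the acylations. A primary tert-butyldimethylsilyl ether survives every step and is removed last with buffered fluoride, which touches neither lactone nor the ester.

**25 to 23 to 22 (C11–C13).** The methylene is the most reactive group and is made last, by elimination from a C11 aminomethyl group (23). That group must come from a C11 enolate equivalent formed without base, since base would remove C6–H first. Compound 22, the silyl ketene acetal that the ring closure itself leaves at C11–C12, is that equivalent. It is therefore trapped in the flask and not hydrolysed, because after protonation at C11 it could only be regenerated with base.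

**22 to 21 (C6–C7, the key disconnection).** C6–C7 is the only ring bond whose two ends are each activated by one of the lactones, one as a dienolate γ-carbon and one as an enoate β-carbon. Cutting here removes the ring, C6 and C7 in one operation and leaves a precursor (21) in which both lactone rings, the trans C4=C5 geometry and all oxidation levels are already in place. The forward reaction has to close a ten-membered ring end to end and to set C7 anti to C9 and C6 in the right sense.

**21 to 20 to 19 to 18 to 17 to 15 (C7=C11, O–Si, O8–C12, C7–C8, C8=CH2).** The C8 butenolide is closed by metathesis (20 to 21) only after the furan has been silylated (19 to 20). Silylation with amine base would enolise every butenolide present, and enolising the C8 butenolide would destroy C8. In 19 the future acceptor is still an open acrylate without γ-hydrogen. The acrylate comes from the allylic alcohol 18, whose C8 centre is set by a ligand-controlled vinyl addition to aldehyde 17, and 17 comes from oxidative cleavage of the terminal alkene of 15.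

**15 to 14 to 13 to 12 to 10 + 11 (C3–C4).** The α-(1-acyloxyalkyl)butenolide is the Morita–Baylis–Hillman adduct of 11 and aldehyde 10, which makes the C3–C4 bond directly at the α-carbon of the furanone. No neighbouring centre can control C3, so the carbinol is oxidised (13) and reduced under catalyst control (14) before the isobutyrate is put on (15).

**10 to 9 to 8 to 7 to 5 to 3 + 4, and 3 to 1 + 2 (C9–C10).** C10 is set first, by auxiliary-controlled allylation of the glutarate half-ester imide 3. The imide carbonyl becomes C14 and the ester carbon becomes C3, so the two ends are differentiated from the start, and the allyl group supplies C9 and C8. Reduction gives lactone 7, which is opened to an amide (8, 9) that reduces cleanly to aldehyde 10.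

## Alternatives that were turned down

**Alternative 1:** The ring is cut at C8–C9. In the forward step SmI2 reduces a C8 aldehyde to its ketyl, which adds to the terminal carbon C9 of an acrylate whose α-carbon is C10. The samarium alkoxide on C8 then acylates with the C14 ester, giving the lactone-bridged ring A1. In its favour, ketyl–acrylate cyclisation is an established way to medium rings, and the bridging lactone fixes C8 and C10 cis, as required. On precedent for the ring-forming event it is stronger than the chosen step. Against it, A1 contains neither lactone of the target. C12 and C15 are still protected primary alcohols, and the only lactone present uses C14, which must end as CH2OH. After the key step the C14 lactone would have to be reduced next to the C3 isobutyrate, three silyl or benzyl ethers removed selectively, and two alcohols oxidised and lactonised. The open-chain substrate must also already hold C3, C6, C7 and the trisubstituted C4=C5 alkene, and it exposes an allylic ester to a one-electron reductant. The chosen route gives up that precedent but closes the ring with both lactones and every oxidation level in place, so that three steps follow the key step and not a long sequence of redox and protecting-group operations.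

**Alternative 2:** Here C5–C10 is broken and C2–C3 formed: the potassium alkoxide (KH, 18-crown-6) of a trans-1,2-dialkenylcyclohexanol undergoes an anionic oxy-Cope rearrangement through a chair to the ten-membered ketone A2. In its favour, this is the most dependable route to a cyclodecene. The chair fixes the trans C4=C5 geometry and relays configuration to C3, and the C6–C7–C8 triad can be set beforehand on a six-membered ring. On ring formation and on control of the triad it is stronger than the chosen step. Against it, A2 has a ketone at C10 and lacks C14, so the hydroxymethyl group and the C10 centre must be added afterwards to a flexible ten-membered ketone with no reliable facial bias. The C3 configuration depends on a geometrically pure enol ether. Both lactones still have to be made by oxidising C12 and C15 after removing several different protecting groups, and two methoxymethyl ethers must be cleaved by acid next to an allylic system before the isobutyrate can go on. The chosen route sets C10 first with an auxiliary, carries C14 from the start and needs far fewer steps after ring closure; what it offers in place of the secure rearrangement is step economy and a precursor with three independently set centres.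

**Alternative 3:** This cuts O8–C12 and C11–C12, so that C12 enters as carbon monoxide. PdCl2 with thiourea under CO turns the C8 hydroxyl into an alkoxycarbonylpalladium species, which adds across a C11≡C13 ethynyl group on C7 and closes the methylene lactone. The product A3 has the same structure as 25. In its favour, it is a known reaction of homopropargylic alcohols and makes the methylene lactone in one step without any enolate or base, which is more direct than the trapping and elimination used here. Against it, it is an end-game operation and leaves the real problem untouched: the complete ten-membered ring with the butenolide, C6, and a C7 ethynyl group trans to the C8 hydroxyl must first be made by some other ring closure. An ethynyl group on C7 cannot serve as the acceptor for C6–C7 formation, so the two ideas cannot be combined. The chosen key step delivers the ring, C6, C7 and the C11 enolate equivalent together, so that the methylene costs only one further step.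

Key step: step 16

Assumption: in 12, 16, 23 and 24 one centre (C3, the ozonide carbon, or C11) is left undefined because it is destroyed in the next operation.

Step 1
Reactants: 1 (S)-4-benzyl-2-oxazolidinone; 2 methyl 5-chloro-5-oxopentanoate
Product: 3 methyl 5-[(4S)-4-benzyl-2-oxo-1,3-oxazolidin-3-yl]-5-oxopentanoate
Conditions: n-BuLi, THF, −78 °C; then 2, −78 → 0 °C
Reagents that add atoms: none
Why: N-acylation of the lithiated oxazolidinone by the acid chloride; the methyl ester is much less electrophilic and should stay intact, which gives a glutarate with C14 as imide and C3 as ester.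

Step 2
Reactants: 3 methyl 5-[(4S)-4-benzyl-2-oxo-1,3-oxazolidin-3-yl]-5-oxopentanoate; 4 allyl bromide
Product: 5 methyl (4R)-4-{[(4S)-4-benzyl-2-oxo-1,3-oxazolidin-3-yl]carbonyl}hept-6-enoate
Conditions: NaN(SiMe3)2, THF, −78 °C; then 4, −78 → −40 °C
Reagents that add atoms: none
Why: Evans asymmetric alkylation: the imide (more acidic than the ester) gives the chelated (Z)-sodium enolate, which is allylated on the face away from the benzyl group and so sets C10 as R; attack of the enolate on its own ester would need a four-membered ring and is not expected.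

Step 3
Reactants: 5 methyl (4R)-4-{[(4S)-4-benzyl-2-oxo-1,3-oxazolidin-3-yl]carbonyl}hept-6-enoate
Product: 7 (5R)-5-(prop-2-en-1-yl)oxan-2-one, via hydroxy ester 6 (not isolated)
Conditions: NaBH4, THF/H2O, 0 → 20 °C; then p-TsOH (cat.), CH2Cl2, 20 °C
Reagents that add atoms: none
Why: Reductive cleavage of the N-acyl oxazolidinone by borohydride gives the primary alcohol and frees the auxiliary, while the methyl ester is inert to NaBH4; acid then closes the 5-hydroxy ester to the δ-lactone, which separates easily from the auxiliary.

Step 4
Reactants: 7 (5R)-5-(prop-2-en-1-yl)oxan-2-one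
Product: 8 (4R)-4-(hydroxymethyl)-N-methoxy-N-methylhept-6-enamide
Conditions: MeNH(OMe)·HCl, i-PrMgCl, THF, −20 → 0 °C
Reagents that add atoms: N,O-dimethylhydroxylamine hydrochloride, CNOC.Cl
Why: Aminolysis of the lactone by the magnesium amide (Weinreb amide formation) frees the C14 hydroxyl and puts C3 at a level that can be reduced to the aldehyde without over-reduction.

Step 5
Reactants: 8 (4R)-4-(hydroxymethyl)-N-methoxy-N-methylhept-6-enamide
Product: 9 (4R)-4-{[(tert-butyldimethylsilyl)oxy]methyl}-N-methoxy-N-methylhept-6-enamide
Conditions: TBSCl, imidazole, CH2Cl2, 20 °C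
Reagents that add atoms: tert-butyldimethylsilyl chloride, CC(C)(C)[Si](C)(C)Cl
Why: Silylation of the primary alcohol; it also stops the hydroxy amide from closing back to the lactone.

Step 6
Reactants: 9 (4R)-4-{[(tert-butyldimethylsilyl)oxy]methyl}-N-methoxy-N-methylhept-6-enamide
Product: 10 (4R)-4-{[(tert-butyldimethylsilyl)oxy]methyl}hept-6-enal
Conditions: i-Bu2AlH, THF, −78 °C; aq. potassium sodium tartrate
Reagents that add atoms: none
Why: Hydride reduction of a Weinreb amide stops at the chelated tetrahedral intermediate, which gives the aldehyde only on work-up.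

Step 7
Reactants: 10 (4R)-4-{[(tert-butyldimethylsilyl)oxy]methyl}hept-6-enal; 11 furan-2(5H)-one
Product: 12 3-[(4R)-4-{[(tert-butyldimethylsilyl)oxy]methyl}-1-hydroxyhept-6-en-1-yl]furan-2(5H)-one (both C3 epimers)
Conditions: 11 (3 equiv), n-Bu3P (20 mol %), 1,1'-bi-2-naphthol (10 mol %), THF, 20 °C
Reagents that add atoms: none
Why: Morita–Baylis–Hillman reaction: the phosphine adds to the β-carbon of 11, the enolate adds through the α-carbon to the aldehyde, and proton transfer with loss of phosphine restores the butenolide; the phenol activates the aldehyde and speeds the proton transfer. C3 is formed without control and is corrected in steps 8 and 9.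

Step 8
Reactants: 12 3-[(4R)-4-{[(tert-butyldimethylsilyl)oxy]methyl}-1-hydroxyhept-6-en-1-yl]furan-2(5H)-one
Product: 13 3-[(4R)-4-{[(tert-butyldimethylsilyl)oxy]methyl}hept-6-enoyl]furan-2(5H)-one
Conditions: Dess–Martin periodinane, CH2Cl2, 0 °C
Reagents that add atoms: none
Why: Dess–Martin oxidation of the secondary alcohol under neutral, non-aqueous conditions converges both C3 epimers on one ketone; the doubly activated alkene sees neither base nor nucleophile and is used at once.

Step 9
Reactants: 13 3-[(4R)-4-{[(tert-butyldimethylsilyl)oxy]methyl}hept-6-enoyl]furan-2(5H)-one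
Product: 14 3-[(1S,4R)-4-{[(tert-butyldimethylsilyl)oxy]methyl}-1-hydroxyhept-6-en-1-yl]furan-2(5H)-one
Conditions: (R)-2-methyl-CBS-oxazaborolidine (0.5 equiv), catecholborane, toluene, −78 °C
Reagents that add atoms: none
Why: Corey–Bakshi–Shibata reduction: the ketone binds to boron anti to the larger butenolide substituent and hydride is delivered to one face, so the (R)-catalyst should give the (S)-carbinol with the CH2 chain as the small group. Catecholborane at −78 °C leaves the terminal alkene alone and favours 1,2- over 1,4-reduction.

Step 10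
Reactants: 14 3-[(1S,4R)-4-{[(tert-butyldimethylsilyl)oxy]methyl}-1-hydroxyhept-6-en-1-yl]furan-2(5H)-one
Product: 15 (1S,4R)-4-{[(tert-butyldimethylsilyl)oxy]methyl}-1-(2-oxo-2,5-dihydrofuran-3-yl)hept-6-en-1-yl 2-methylpropanoate
Conditions: (i-PrCO)2O, Et3N, DMAP (cat.), CH2Cl2, 0 °C
Reagents that add atoms: isobutyric anhydride, CC(C)C(=O)OC(=O)C(C)C
Why: DMAP-catalysed acylation of the secondary alcohol; the ester of the target is in place from here on, and short contact with amine at 0 °C should not isomerise the butenolide.

Step 11
Reactants: 15 (1S,4R)-4-{[(tert-butyldimethylsilyl)oxy]methyl}-1-(2-oxo-2,5-dihydrofuran-3-yl)hept-6-en-1-yl 2-methylpropanoate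
Product: 17 (1S,4R)-4-{[(tert-butyldimethylsilyl)oxy]methyl}-6-oxo-1-(2-oxo-2,5-dihydrofuran-3-yl)hexyl 2-methylpropanoate, via ozonide 16 (not isolated)
Conditions: O3, CH2Cl2, −78 °C; then PPh3, −78 → 20 °C
Reagents that add atoms: ozone, [O-][O+]=O
Why: Ozonolysis of the electron-rich monosubstituted alkene; the conjugated, electron-poor C4=C5 bond reacts far more slowly with ozone, and reductive work-up gives the C8 aldehyde.

Step 12
Reactants: 17 (1S,4R)-4-{[(tert-butyldimethylsilyl)oxy]methyl}-6-oxo-1-(2-oxo-2,5-dihydrofuran-3-yl)hexyl 2-methylpropanoate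
Product: 18 (1S,4R,6R)-4-{[(tert-butyldimethylsilyl)oxy]methyl}-6-hydroxy-1-(2-oxo-2,5-dihydrofuran-3-yl)oct-7-en-1-yl 2-methylpropanoate
Conditions: (CH2=CH)2Zn (salt-free, prepared beforehand from CH2=CHMgBr and ZnCl2), (−)-MIB [(2S)-3-exo-morpholinoisoborneol] (10 mol %), toluene, −20 → 0 °C; aq. NH4Cl
Reagents that add atoms: divinylzinc, C=C[Zn]C=C
Why: Amino-alcohol-catalysed enantioselective addition of a vinylzinc reagent to an aldehyde: the zinc alkoxide of (−)-MIB directs the vinyl group to the Si face, which corresponds to the (R)-carbinol at C8. The organozinc should not touch lactone, ester or conjugated alkene, and C10 is too remote to override the ligand.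

Step 13
Reactants: 18 (1S,4R,6R)-4-{[(tert-butyldimethylsilyl)oxy]methyl}-6-hydroxy-1-(2-oxo-2,5-dihydrofuran-3-yl)oct-7-en-1-yl 2-methylpropanoate
Product: 19 (1S,4R,6R)-4-{[(tert-butyldimethylsilyl)oxy]methyl}-1-(2-oxo-2,5-dihydrofuran-3-yl)-6-(prop-2-enoyloxy)oct-7-en-1-yl 2-methylpropanoate
Conditions: CH2=CHCOCl, i-Pr2NEt, CH2Cl2, −40 → 0 °C
Reagents that add atoms: acryloyl chloride, C=CC(=O)Cl
Why: O-acylation of the allylic alcohol with a hindered amine base; the low temperature avoids amine addition to the acrylate.

Step 14
Reactants: 19 (1S,4R,6R)-4-{[(tert-butyldimethylsilyl)oxy]methyl}-1-(2-oxo-2,5-dihydrofuran-3-yl)-6-(prop-2-enoyloxy)oct-7-en-1-yl 2-methylpropanoate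
Product: 20 (1S,4R,6R)-4-{[(tert-butyldimethylsilyl)oxy]methyl}-6-(prop-2-enoyloxy)-1-{2-[(triisopropylsilyl)oxy]furan-3-yl}oct-7-en-1-yl 2-methylpropanoate
Conditions: i-Pr3SiOTf, Et3N, CH2Cl2, 0 °C
Reagents that add atoms: triisopropylsilyl trifluoromethanesulfonate, CC(C)[Si](OS(=O)(=O)C(F)(F)F)(C(C)C)C(C)C
Why: Soft enolisation: the silyl triflate activates the C15 carbonyl and Et3N removes a C6 proton to give the aromatic 2-silyloxyfuran. The butenolide is the only γ-enolisable carbonyl in 19 (the acrylate has no γ-hydrogen), so C8 is untouched; this is why the furan is made before the second butenolide exists.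

Step 15
Reactants: 20 (1S,4R,6R)-4-{[(tert-butyldimethylsilyl)oxy]methyl}-6-(prop-2-enoyloxy)-1-{2-[(triisopropylsilyl)oxy]furan-3-yl}oct-7-en-1-yl 2-methylpropanoate
Product: 21 (1S,4R)-4-{[(tert-butyldimethylsilyl)oxy]methyl}-5-[(2R)-5-oxo-2,5-dihydrofuran-2-yl]-1-{2-[(triisopropylsilyl)oxy]furan-3-yl}pentyl 2-methylpropanoate
Conditions: second-generation Grubbs catalyst (H2IMes)(PCy3)Cl2Ru=CHPh (5 mol %), CH2Cl2 (5 mM), 40 °C
Reagents that add atoms: none
Why: Ring-closing metathesis of the acrylate with the allylic vinyl group closes the (R)-5-substituted furan-2(5H)-one and releases ethene under neutral conditions; the aromatic silyloxyfuran offers no metathesis-active alkene, and dilution suppresses cross metathesis.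

Step 16
Reactants: 21 (1S,4R)-4-{[(tert-butyldimethylsilyl)oxy]methyl}-5-[(2R)-5-oxo-2,5-dihydrofuran-2-yl]-1-{2-[(triisopropylsilyl)oxy]furan-3-yl}pentyl 2-methylpropanoate
Product: 23 the 13-(dimethylamino)-11,13-dihydro derivative of 25 (ten-membered ring closed; C11 epimers), via silyl ketene acetal 22 (not isolated)
Conditions: Sc(OTf)3 (20 mol %), 2,6-di-tert-butyl-4-methylpyridine (30 mol %), 4 Å MS, CH2Cl2 (1 mM, slow addition of 21), −40 → −10 °C; then CH2=NMe2+ I−, MeCN, −10 → 20 °C
Reagents that add atoms: Eschenmoser's salt (N,N-dimethylmethyleneiminium iodide), C=[N+](C)C.[I-]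
Why: Proposed new method: Sc(OTf)3 binds the C12 carbonyl of the butenolide and the silyl dienol ether attacks C7 through its terminus C6 (furan C5); the 2-silyloxyfuranium ion so formed passes its i-Pr3Si group, by way of i-Pr3SiOTf, to the scandium enolate, which gives the C11=C12 silyl ketene acetal 22 and the C4=C5 butenolide and frees the catalyst. The closest known reaction type is the intermolecular Lewis-acid-catalysed vinylogous Mukaiyama–Michael addition of 2-silyloxyfurans to enones and to furan-2(5H)-ones; what is new is its use between two tethered lactone rings to close a medium ring. The ten-membered ring closes in a 10-exo-trig mode (C11 stays outside the new ring) with the nucleophilic π-system endocyclic; because both reacting carbons sit in flat five-membered rings, only the five sp3 carbons C9–C10–C1–C2–C3 have to fold, and the trans C4=C5 geometry follows from C15 and C6 being cis in the furan. C7 is set by C8: the furan should add to the face of the butenolide opposite the C9 substituent, as in intermolecular additions to 5-substituted furan-2(5H)-ones, and the seven-atom chain from C8 to C6 is long enough to reach that face, which gives the trans-fused lactone. C6 is set by the face of the planar furan that the tether presents, with the C3 oxygen and the C10 silyloxymethyl group expected to point outward in the folding chain; this relative topicity has no direct precedent and has to be checked on 23. The step needs γ- over α-attack of the dienol ether (secured by the substituent on C4 and the usual γ-preference of 2-silyloxyfurans), ring closure over oligomerisation (1 mM, slow addition) and survival of the C3 ester, which is vinylogous to the silyloxy group (low temperature, catalytic Lewis acid, hindered pyridine as proton scavenger). The silyl ketene acetal is then the only C11 enolate equivalent that can be made without base: it adds to the iminium salt in a Mannich reaction of a known type and gives 23.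

Step 17
Reactants: 23 the 13-(dimethylamino)-11,13-dihydro derivative of 25
Product: 25 (3S,6R,7S,8R,10R)-14-[(tert-butyldimethylsilyl)oxy]-3-(2-methylpropanoyloxy)germacra-4,11(13)-diene-12,8:15,6-diolide, via ammonium iodide 24 (not isolated)
Conditions: MeI, CH2Cl2, 20 °C; then aq. NaHCO3, EtOAc, 20 °C
Reagents that add atoms: iodomethane, CI (its methyl group is carried by 24 and leaves again as trimethylamine)
Why: Quaternisation of the Mannich base and β-elimination of trimethylamine (E1cB through the C11 position, which the ammonium group acidifies) give the α-methylene lactone; NaHCO3 is too weak to remove C6–H.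

Step 18
Reactants: 25 (3S,6R,7S,8R,10R)-14-[(tert-butyldimethylsilyl)oxy]-3-(2-methylpropanoyloxy)germacra-4,11(13)-diene-12,8:15,6-diolide
Product: 26 CNP0332805.1, (3S,6R,7S,8R,10R)-14-hydroxy-3-(2-methylpropanoyloxy)germacra-4,11(13)-diene-12,8:15,6-diolide
Conditions: HF·pyridine, pyridine, THF, 0 → 20 °C
Reagents that add atoms: none
Why: Fluoride cleavage of the primary silyl ether under buffered, non-basic conditions, which should leave the methylene lactone, the butenolide and the isobutyrate untouched.

## Compound list

1 | (S)-4-benzyl-2-oxazolidinone | O=C1N[C@@H](Cc2ccccc2)CO1 | starting material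
2 | methyl 5-chloro-5-oxopentanoate | COC(=O)CCCC(=O)Cl | starting material
3 | methyl 5-[(4S)-4-benzyl-2-oxo-1,3-oxazolidin-3-yl]-5-oxopentanoate | COC(=O)CCCC(=O)N1[C@@H](Cc2ccccc2)COC1=O | intermediate
4 | allyl bromide | C=CCBr | starting material
5 | methyl (4R)-4-{[(4S)-4-benzyl-2-oxo-1,3-oxazolidin-3-yl]carbonyl}hept-6-enoate | C=CC[C@H](C(=O)N1[C@@H](Cc2ccccc2)COC1=O)CCC(=O)OC | intermediate
6 | methyl (4R)-4-(hydroxymethyl)hept-6-enoate (not isolated) | C=CC[C@H](CO)CCC(=O)OC | intermediate
7 | (5R)-5-(prop-2-en-1-yl)oxan-2-one | C=CC[C@@H]1COC(=O)CC1 | intermediate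
8 | (4R)-4-(hydroxymethyl)-N-methoxy-N-methylhept-6-enamide | C=CC[C@H](CO)CCC(=O)N(C)OC | intermediate
9 | (4R)-4-{[(tert-butyldimethylsilyl)oxy]methyl}-N-methoxy-N-methylhept-6-enamide | C=CC[C@H](CO[Si](C)(C)C(C)(C)C)CCC(=O)N(C)OC | intermediate
10 | (4R)-4-{[(tert-butyldimethylsilyl)oxy]methyl}hept-6-enal | C=CC[C@H](CO[Si](C)(C)C(C)(C)C)CCC=O | intermediate
11 | furan-2(5H)-one | O=C1OCC=C1 | starting material
12 | 3-[(4R)-4-{[(tert-butyldimethylsilyl)oxy]methyl}-1-hydroxyhept-6-en-1-yl]furan-2(5H)-one (both C3 epimers) | C=CC[C@H](CO[Si](C)(C)C(C)(C)C)CCC(O)C1=CCOC1=O | intermediate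
13 | 3-[(4R)-4-{[(tert-butyldimethylsilyl)oxy]methyl}hept-6-enoyl]furan-2(5H)-one | C=CC[C@H](CO[Si](C)(C)C(C)(C)C)CCC(=O)C1=CCOC1=O | intermediate
14 | 3-[(1S,4R)-4-{[(tert-butyldimethylsilyl)oxy]methyl}-1-hydroxyhept-6-en-1-yl]furan-2(5H)-one | C=CC[C@H](CO[Si](C)(C)C(C)(C)C)CC[C@H](O)C1=CCOC1=O | intermediate
15 | (1S,4R)-4-{[(tert-butyldimethylsilyl)oxy]methyl}-1-(2-oxo-2,5-dihydrofuran-3-yl)hept-6-en-1-yl 2-methylpropanoate | C=CC[C@H](CO[Si](C)(C)C(C)(C)C)CC[C@H](OC(=O)C(C)C)C1=CCOC1=O | intermediate
16 | ozonide of 15 (1,2,4-trioxolane from the terminal alkene; not isolated) | C1OC(C[C@H](CO[Si](C)(C)C(C)(C)C)CC[C@H](OC(=O)C(C)C)C2=CCOC2=O)OO1 | intermediate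
17 | (1S,4R)-4-{[(tert-butyldimethylsilyl)oxy]methyl}-6-oxo-1-(2-oxo-2,5-dihydrofuran-3-yl)hexyl 2-methylpropanoate | O=CC[C@H](CO[Si](C)(C)C(C)(C)C)CC[C@H](OC(=O)C(C)C)C1=CCOC1=O | intermediate
18 | (1S,4R,6R)-4-{[(tert-butyldimethylsilyl)oxy]methyl}-6-hydroxy-1-(2-oxo-2,5-dihydrofuran-3-yl)oct-7-en-1-yl 2-methylpropanoate | C=C[C@H](O)C[C@H](CO[Si](C)(C)C(C)(C)C)CC[C@H](OC(=O)C(C)C)C1=CCOC1=O | intermediate
19 | (1S,4R,6R)-4-{[(tert-butyldimethylsilyl)oxy]methyl}-1-(2-oxo-2,5-dihydrofuran-3-yl)-6-(prop-2-enoyloxy)oct-7-en-1-yl 2-methylpropanoate | C=CC(=O)O[C@@H](C=C)C[C@H](CO[Si](C)(C)C(C)(C)C)CC[C@H](OC(=O)C(C)C)C1=CCOC1=O | intermediate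
20 | (1S,4R,6R)-4-{[(tert-butyldimethylsilyl)oxy]methyl}-6-(prop-2-enoyloxy)-1-{2-[(triisopropylsilyl)oxy]furan-3-yl}oct-7-en-1-yl 2-methylpropanoate | C=CC(=O)O[C@@H](C=C)C[C@H](CO[Si](C)(C)C(C)(C)C)CC[C@H](OC(=O)C(C)C)c1ccoc1O[Si](C(C)C)(C(C)C)C(C)C | intermediate
21 | (1S,4R)-4-{[(tert-butyldimethylsilyl)oxy]methyl}-5-[(2R)-5-oxo-2,5-dihydrofuran-2-yl]-1-{2-[(triisopropylsilyl)oxy]furan-3-yl}pentyl 2-methylpropanoate (key-step precursor) | O=C1C=C[C@@H](C[C@H](CO[Si](C)(C)C(C)(C)C)CC[C@H](OC(=O)C(C)C)c2ccoc2O[Si](C(C)C)(C(C)C)C(C)C)O1 | intermediate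
22 | (3S,6R,7S,8R,10R) ring-closed C11=C12 triisopropylsilyl ketene acetal: ten-membered ring with C4=C5 butenolide, C12 bearing O–Si(i-Pr)3, C14 silyl ether, C3 isobutyrate (not isolated) | C1=C(O[Si](C(C)C)(C(C)C)C(C)C)O[C@@H]2C[C@H](CO[Si](C)(C)C(C)(C)C)CC[C@H](OC(=O)C(C)C)C3=C[C@@H](OC3=O)[C@@H]12 | intermediate
23 | 13-(dimethylamino)-11,13-dihydro derivative of 25 (C11 epimers) | CN(C)CC1C(=O)O[C@@H]2C[C@H](CO[Si](C)(C)C(C)(C)C)CC[C@H](OC(=O)C(C)C)C3=C[C@@H](OC3=O)[C@@H]12 | intermediate
24 | N-methyl quaternary ammonium iodide of 23 (not isolated) | C[N+](C)(C)CC1C(=O)O[C@@H]2C[C@H](CO[Si](C)(C)C(C)(C)C)CC[C@H](OC(=O)C(C)C)C3=C[C@@H](OC3=O)[C@@H]12.[I-] | intermediate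
25 | (3S,6R,7S,8R,10R)-14-[(tert-butyldimethylsilyl)oxy]-3-(2-methylpropanoyloxy)germacra-4,11(13)-diene-12,8:15,6-diolide | C=C1C(=O)O[C@@H]2C[C@H](CO[Si](C)(C)C(C)(C)C)CC[C@H](OC(=O)C(C)C)C3=C[C@@H](OC3=O)[C@@H]12 | intermediate
26 | CNP0332805.1, (3S,6R,7S,8R,10R)-14-hydroxy-3-(2-methylpropanoyloxy)germacra-4,11(13)-diene-12,8:15,6-diolide | C=C1C(=O)O[C@@H]2C[C@H](CO)CC[C@H](OC(=O)C(C)C)C3=C[C@@H](OC3=O)[C@@H]12 | target

## Step count and least certain steps

Total: 18 steps. Longest linear sequence: 18 steps (from 1 and 2 to 26); 4 and 11 enter along this single line.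

**Step 16 (key step, proposed new method).** Most likely to fail is the ring closure itself: transannular strain in the ten-membered transition state can let intermolecular addition and oligomerisation win even at 1 mM. Beside that, the Lewis acid may ionise the C3 ester, which is conjugated to the silyloxy group. The furan may add through the wrong face and give the C6 epimer, or add syn to C9 and give the cis lactone. Finally, the silyl ketene acetal may be protodesilylated before the iminium salt is added, which would forfeit the base-free route to the methylene.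

The fallback uses known reactions only: the C6–C7 bond is made between two molecules and the ring is closed afterwards at C3–C4. It sets out from 9 and 11 and returns at 23.
- Bromination and dehydrobromination of 11 (Br2; Et3N) give 3-bromofuran-2(5H)-one F1, and i-Pr3SiOTf/Et3N gives 3-bromo-2-[(triisopropylsilyl)oxy]furan F2.
- Amide 9 is taken through the operations of steps 11, 12, 13 and 15 (O3 then PPh3; (CH2=CH)2Zn with (−)-MIB; CH2=CHCOCl; second-generation Grubbs catalyst). This gives in turn the C8 aldehyde (4R)-4-{[(tert-butyldimethylsilyl)oxy]methyl}-N-methoxy-N-methyl-6-oxohexanamide F3, the allylic alcohol (4R,6R)-4-{[(tert-butyldimethylsilyl)oxy]methyl}-6-hydroxy-N-methoxy-N-methyloct-7-enamide F4, its acrylate F5 and the butenolide amide (4R)-4-{[(tert-butyldimethylsilyl)oxy]methyl}-N-methoxy-N-methyl-5-[(2R)-5-oxo-2,5-dihydrofuran-2-yl]pentanamide F6.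
- F6 and F2 are joined with Sc(OTf)3 at −78 °C, anti to the C9 substituent, and the silyl ketene acetal is trapped with CH2=NMe2+ I− as in step 16 to give the bromobutenolide Mannich base F7. C6 epimers, if formed, would be separated here.
- Cp2Zr(H)Cl reduces the Weinreb amide to the C3 aldehyde F8 without touching the lactones.
- CrCl2 with catalytic NiCl2 in DMF at high dilution (Nozaki–Hiyama–Kishi reaction) joins C4–Br to the C3 aldehyde and gives the ten-membered ring carbinol F9.
- Acylation with (i-PrCO)2O, or Mitsunobu esterification with isobutyric acid if C3 is formed with the opposite configuration, gives 23.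

**Step 15.** The silyloxyfuran may not survive the metathesis: ruthenium hydride species or traces of acid could protodesilylate it, and the catalyst could be sequestered by the electron-rich diene, so that the acrylate closes slowly. The fallback reverses the order so that the furan is attached last. It sets out from 9, uses the butenolide amide F6 and the bromofuran F2 described under step 16, and returns at 21. Cp2Zr(H)Cl reduces F6 to the aldehyde (4R)-4-{[(tert-butyldimethylsilyl)oxy]methyl}-5-[(2R)-5-oxo-2,5-dihydrofuran-2-yl]pentanal F10. F2 is converted by bromine–lithium exchange (n-BuLi, −78 °C) and EtZnCl into the furylzinc reagent, which is added to F10 in the presence of (+)-MIB (the enantiomer of the ligand of step 12, for Re-face delivery and the (S)-carbinol). The zinc alkoxide is acylated in the flask with (i-PrCO)2O to give 21.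

**Step 9 (and with it steps 7 and 8).** The ketone 13 is a doubly activated Michael acceptor. Hydride may be delivered to C5 instead of the carbonyl, the catalyst may bind the lactone carbonyl and lose facial selectivity, and 13 may decompose before it is reduced; the preceding Morita–Baylis–Hillman step may also stall with an enolisable aldehyde. The fallback sets C3 by an auxiliary-controlled aldol reaction and introduces the ring double bond afterwards. It sets out from 10 and returns at 14.
- The boron enolate (n-Bu2BOTf, i-Pr2NEt) of (R)-4-benzyl-3-{4-[(4-methoxybenzyl)oxy]butanoyl}-1,3-oxazolidin-2-one F11 adds to 10 and gives the syn aldol adduct F12 with the (S)-carbinol at C3.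
- DDQ removes the 4-methoxybenzyl group, and the freed hydroxyl closes the γ-lactone with release of the auxiliary to give the 3-(1-hydroxyalkyl)oxolan-2-one F13.
- The dianion (LiN(i-Pr)2, 2.2 equiv) is selenenylated with PhSeBr at the lactone α-carbon to give the selenide F14.
- H2O2 forms the selenoxide, which eliminates into the ring, away from the carbinol carbon, and gives 14.

**Step 12.** Facial selectivity may be insufficient, through uncatalysed background addition to an unhindered, β-branched aldehyde; the C8 epimers would then only diverge at the key step. The fallback sets C8 by epoxidation and not by carbonyl addition. It sets out from 15 and returns at 18, replacing steps 11 and 12.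
- Cross metathesis of 15 with (Z)-but-2-ene-1,4-diol (second-generation Grubbs catalyst) gives the (E)-allylic alcohol F15.
- Sharpless epoxidation (Ti(Oi-Pr)4, D-(−)-diethyl tartrate, t-BuOOH) gives the (2R,3R)-epoxy alcohol F16.
- I2, PPh3 and imidazole give the epoxy iodide F17.
- Zn dust in EtOH opens F17 reductively to the (R)-allylic alcohol 18.

## Further compounds

F1 | step 16 | 3-bromofuran-2(5H)-one | O=C1OCC=C1Br
F2 | step 16 | 3-bromo-2-[(triisopropylsilyl)oxy]furan | Brc1ccoc1O[Si](C(C)C)(C(C)C)C(C)C
F3 | step 16 | (4R)-4-{[(tert-butyldimethylsilyl)oxy]methyl}-N-methoxy-N-methyl-6-oxohexanamide | O=CC[C@H](CO[Si](C)(C)C(C)(C)C)CCC(=O)N(C)OC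
F4 | step 16 | (4R,6R)-4-{[(tert-butyldimethylsilyl)oxy]methyl}-6-hydroxy-N-methoxy-N-methyloct-7-enamide | C=C[C@H](O)C[C@H](CO[Si](C)(C)C(C)(C)C)CCC(=O)N(C)OC
F5 | step 16 | (3R,5R)-5-{[(tert-butyldimethylsilyl)oxy]methyl}-8-[methoxy(methyl)amino]-8-oxooct-1-en-3-yl prop-2-enoate | C=CC(=O)O[C@@H](C=C)C[C@H](CO[Si](C)(C)C(C)(C)C)CCC(=O)N(C)OC
F6 | step 16 | (4R)-4-{[(tert-butyldimethylsilyl)oxy]methyl}-N-methoxy-N-methyl-5-[(2R)-5-oxo-2,5-dihydrofuran-2-yl]pentanamide | O=C1C=C[C@@H](C[C@H](CO[Si](C)(C)C(C)(C)C)CCC(=O)N(C)OC)O1
F7 | step 16 | open-chain Mannich base: trans-4,5-disubstituted 3-(dimethylaminomethyl)oxolan-2-one carrying the 4-bromo-5-oxo-2,5-dihydrofuran-2-yl group at C7 and the Weinreb amide chain at C8 | CN(C)CC1C(=O)O[C@H](C[C@H](CO[Si](C)(C)C(C)(C)C)CCC(=O)N(C)OC)[C@H]1[C@H]2C=C(Br)C(=O)O2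
F8 | step 16 | C3 aldehyde corresponding to F7 | CN(C)CC1C(=O)O[C@H](C[C@H](CO[Si](C)(C)C(C)(C)C)CCC=O)[C@H]1[C@H]2C=C(Br)C(=O)O2
F9 | step 16 | C3 alcohol corresponding to 23 (ten-membered ring carbinol) | CN(C)CC1C(=O)O[C@@H]2C[C@H](CO[Si](C)(C)C(C)(C)C)CC[C@H](O)C3=C[C@@H](OC3=O)[C@@H]12
F10 | step 15 | (4R)-4-{[(tert-butyldimethylsilyl)oxy]methyl}-5-[(2R)-5-oxo-2,5-dihydrofuran-2-yl]pentanal | O=C1C=C[C@@H](C[C@H](CO[Si](C)(C)C(C)(C)C)CCC=O)O1
F11 | step 9 | (R)-4-benzyl-3-{4-[(4-methoxybenzyl)oxy]butanoyl}-1,3-oxazolidin-2-one | O=C(CCCOCc1ccc(OC)cc1)N1[C@H](Cc2ccccc2)COC1=O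
F12 | step 9 | syn aldol adduct of F11 and 10, (2R,3S) in the acyl chain | O=C(N1[C@H](Cc2ccccc2)COC1=O)[C@H](CCOCc1ccc(OC)cc1)[C@@H](O)CC[C@H](CC=C)CO[Si](C)(C)C(C)(C)C
F13 | step 9 | 3-[(1S,4R)-4-{[(tert-butyldimethylsilyl)oxy]methyl}-1-hydroxyhept-6-en-1-yl]oxolan-2-one | O=C1OCC[C@@H]1[C@@H](O)CC[C@H](CC=C)CO[Si](C)(C)C(C)(C)C
F14 | step 9 | 3-(phenylselanyl) derivative of F13 | O=C1OCCC1([Se]c2ccccc2)[C@@H](O)CC[C@H](CC=C)CO[Si](C)(C)C(C)(C)C
F15 | step 12 | (1S,4R,6E)-4-{[(tert-butyldimethylsilyl)oxy]methyl}-8-hydroxy-1-(2-oxo-2,5-dihydrofuran-3-yl)oct-6-en-1-yl 2-methylpropanoate | OC/C=C/C[C@H](CO[Si](C)(C)C(C)(C)C)CC[C@H](OC(=O)C(C)C)C1=CCOC1=O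
F16 | step 12 | (2R,3R)-epoxy alcohol from F15 | OC[C@H]1O[C@@H]1C[C@H](CO[Si](C)(C)C(C)(C)C)CC[C@H](OC(=O)C(C)C)C2=CCOC2=O
F17 | step 12 | epoxy iodide from F16 | IC[C@H]1O[C@@H]1C[C@H](CO[Si](C)(C)C(C)(C)C)CC[C@H](OC(=O)C(C)C)C2=CCOC2=O
A1 | alternative 1 | ten-membered ring bridged by a C14–O8 γ-lactone, with C3 isobutyrate, C6 and C15 tert-butyldimethylsilyl ethers and a 3-[(4-methoxybenzyl)oxy]prop-1-en-2-yl group on C7 | C=C(COCc3ccc(OC)cc3)[C@H]1[C@H]2C[C@H](C(=O)O2)CC[C@H](OC(=O)C(C)C)/C(CO[Si](C)(C)C(C)(C)C)=C/[C@H]1O[Si](C)(C)C(C)(C)C
A2 | alternative 2 | ten-membered C10 ketone with trans C4=C5, C3 and C6 methoxymethyl ethers, C15 4-methoxybenzyl ether, C8 tert-butyldimethylsilyl ether and a 3-[(tert-butyldimethylsilyl)oxy]prop-1-en-2-yl group on C7 | O=C1CC[C@H](OCOC)/C(COCc2ccc(OC)cc2)=C/[C@@H](OCOC)[C@@H](C(=C)CO[Si](C)(C)C(C)(C)C)[C@H](O[Si](C)(C)C(C)(C)C)C1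
A3 | alternative 3 | C14 tert-butyldimethylsilyl ether of the target (same structure as 25) | C=C1C(=O)O[C@@H]2C[C@H](CO[Si](C)(C)C(C)(C)C)CC[C@H](OC(=O)C(C)C)C3=C[C@@H](OC3=O)[C@@H]12
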